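**Assumption:** the target has no stereocentre or stereogenic axis (its SMILES carries no stereodescriptor), so it is one achiral compound and no enantiocontrol is needed.

## Retrosynthetic overview

1. Target 16 ⇐ 5,7-di-O-benzyl ether 15 (hydrogenolysis) ⇐ flavonol 14 (3-O-methylation).
2. 14 ⇐ flavone 12 (C3 oxygenation by epoxidation and ring opening) ⇐ chalcone 10 (oxidative cyclisation).
3. 10 ⇐ ring A ketone 7 + ring B aldehyde 8 by Claisen–Schmidt aldol condensation; the new C–C bond becomes C2–C3 of the flavone.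
4. 7 ⇐ phloroacetophenone 1 by dibenzylation, ring dibromination and double methoxylation; the symmetry of 1 removes any regiochemical question.
5. Ring order: rings A and B are bought as benzene rings; ring C (the pyranone) is the only ring formed, in step 5.

## Route

**Step 1**
Reactants: 1 1-(2,4,6-trihydroxyphenyl)ethanone (phloroacetophenone)
Product: 3 1-[2,4-bis(benzyloxy)-6-hydroxyphenyl]ethanone, via monobenzyl ether 2 (not isolated)
Conditions: BnBr (2.1 equiv), K2CO3 (2.2 equiv), DMF, 0 °C to rt, 16 h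
Reagents that add atoms: benzyl bromide, BrCc1ccccc1
Why: Williamson ether synthesis in which the 4-OH and then one of the two equivalent ortho OH groups are alkylated, while the last OH is held in a hydrogen bond to the ketone and stays free.

**Step 2**
Reactants: 3 1-[2,4-bis(benzyloxy)-6-hydroxyphenyl]ethanone
Product: 5 1-[4,6-bis(benzyloxy)-3,5-dibromo-2-hydroxyphenyl]ethanone, via monobromide 4 (not isolated)
Conditions: NBS (2.1 equiv), DMF, 0 °C to rt, dark
Reagents that add atoms: N-bromosuccinimide, O=C1CCC(=O)N1Br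
Why: Electrophilic aromatic bromination of the only two free ring positions, each activated by three oxygen donors, which is far faster than alpha-bromination of the ketone or benzylic bromination under ionic conditions.

**Step 3**
Reactants: 5 1-[4,6-bis(benzyloxy)-3,5-dibromo-2-hydroxyphenyl]ethanone
Product: 7 1-[4,6-bis(benzyloxy)-2-hydroxy-3,5-dimethoxyphenyl]ethanone, via bromo methoxy ketone 6 (not isolated)
Conditions: NaOMe (10 equiv, 25% in MeOH), CuBr (0.4 equiv), DMF, 110 °C, N2; then aq. HCl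
Reagents that add atoms: sodium methoxide, [Na+].[O-]C
Why: Copper-catalysed Ullmann-type methoxylation of aryl bromides flanked by oxygen substituents, a reaction class that tolerates a free phenoxide (as in 5-bromovanillin to syringaldehyde) and leaves benzyl ethers untouched.

**Step 4**
Reactants: 7 1-[4,6-bis(benzyloxy)-2-hydroxy-3,5-dimethoxyphenyl]ethanone; 8 2,4,5-trimethoxybenzaldehyde
Product: 10 (E)-1-[4,6-bis(benzyloxy)-2-hydroxy-3,5-dimethoxyphenyl]-3-(2,4,5-trimethoxyphenyl)prop-2-en-1-one, via aldol adduct 9 (not isolated)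
Conditions: KOH (50% aq., 10 equiv), EtOH, rt, 48 h; then cold 2 M HCl
Reagents that add atoms: none
Why: Claisen–Schmidt crossed aldol condensation of the methyl ketone enolate with a non-enolisable aldehyde, followed by E1cB dehydration to the more stable E-enone, which removes the stereocentre of racemic 9.

**Step 5**
Reactants: 10 (E)-1-[4,6-bis(benzyloxy)-2-hydroxy-3,5-dimethoxyphenyl]-3-(2,4,5-trimethoxyphenyl)prop-2-en-1-one
Product: 12 5,7-bis(benzyloxy)-6,8-dimethoxy-2-(2,4,5-trimethoxyphenyl)-4H-chromen-4-one, via flavanone 11 (not isolated)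
Conditions: I2 (0.1 equiv), DMSO, 120 °C, 3 h; aq. Na2S2O3 work-up
Reagents that add atoms: none
Why: Iodine-catalysed oxidative cyclisation in which oxa-Michael closure gives the flavanone, alpha-iodination and loss of HI give the flavone, and DMSO re-oxidises HI to I2; any flavanone already present in crude 10 converges to the same product.

**Step 6**
Reactants: 12 5,7-bis(benzyloxy)-6,8-dimethoxy-2-(2,4,5-trimethoxyphenyl)-4H-chromen-4-one
Product: 14 5,7-bis(benzyloxy)-3-hydroxy-6,8-dimethoxy-2-(2,4,5-trimethoxyphenyl)-4H-chromen-4-one, via flavone epoxide 13 (not isolated)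
Conditions: DMDO (3 equiv, ca. 0.08 M in acetone), CH2Cl2, 0 °C to rt; then p-TsOH·H2O (0.1 equiv), CH2Cl2, rt
Reagents that add atoms: dimethyldioxirane, CC1(C)OO1
Why: Dioxirane epoxidation of the C2–C3 double bond followed by acid-catalysed opening at C2 (cation stabilised by O1 and the aryl group) and loss of the C3 proton gives the 3-hydroxyflavone, so no stereocentre remains.

**Step 7**
Reactants: 14 5,7-bis(benzyloxy)-3-hydroxy-6,8-dimethoxy-2-(2,4,5-trimethoxyphenyl)-4H-chromen-4-one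
Product: 15 5,7-bis(benzyloxy)-3,6,8-trimethoxy-2-(2,4,5-trimethoxyphenyl)-4H-chromen-4-one
Conditions: MeI (3 equiv), K2CO3 (3 equiv), acetone, reflux
Reagents that add atoms: iodomethane, CI
Why: Williamson O-methylation of the acidic enolic 3-OH, which is the only free hydroxyl in the molecule.

**Step 8**
Reactants: 15 5,7-bis(benzyloxy)-3,6,8-trimethoxy-2-(2,4,5-trimethoxyphenyl)-4H-chromen-4-one
Product: 16 5,7-dihydroxy-3,6,8-trimethoxy-2-(2,4,5-trimethoxyphenyl)-4H-chromen-4-one (5,7-dihydroxy-3,6,8,2',4',5'-hexamethoxyflavone)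
Conditions: H2 (1 atm), 10% Pd/C, THF/MeOH 1:1, rt
Reagents that add atoms: none
Why: Catalytic hydrogenolysis cleaves both benzyl aryl ethers, while the fully substituted vinylogous-ester C2–C3 double bond and the aryl methyl ethers are not reduced at 1 atm and room temperature.

## Compound list

1 | 1-(2,4,6-trihydroxyphenyl)ethanone (phloroacetophenone) | CC(=O)c1c(O)cc(O)cc1O | starting material
2 | 1-[4-(benzyloxy)-2,6-dihydroxyphenyl]ethanone | CC(=O)c1c(O)cc(OCc2ccccc2)cc1O | intermediate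
3 | 1-[2,4-bis(benzyloxy)-6-hydroxyphenyl]ethanone | CC(=O)c1c(O)cc(OCc2ccccc2)cc1OCc1ccccc1 | intermediate
4 | 1-[4,6-bis(benzyloxy)-3-bromo-2-hydroxyphenyl]ethanone | CC(=O)c1c(O)c(Br)c(OCc2ccccc2)cc1OCc1ccccc1 | intermediate
5 | 1-[4,6-bis(benzyloxy)-3,5-dibromo-2-hydroxyphenyl]ethanone | CC(=O)c1c(O)c(Br)c(OCc2ccccc2)c(Br)c1OCc1ccccc1 | intermediate
6 | 1-[4,6-bis(benzyloxy)-5-bromo-2-hydroxy-3-methoxyphenyl]ethanone | CC(=O)c1c(O)c(OC)c(OCc2ccccc2)c(Br)c1OCc1ccccc1 | intermediate
7 | 1-[4,6-bis(benzyloxy)-2-hydroxy-3,5-dimethoxyphenyl]ethanone | CC(=O)c1c(O)c(OC)c(OCc2ccccc2)c(OC)c1OCc1ccccc1 | intermediate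
8 | 2,4,5-trimethoxybenzaldehyde | COc1cc(OC)c(C=O)cc1OC | starting material
9 | 1-[4,6-bis(benzyloxy)-2-hydroxy-3,5-dimethoxyphenyl]-3-hydroxy-3-(2,4,5-trimethoxyphenyl)propan-1-one (racemic) | COc1cc(OC)c(C(O)CC(=O)c2c(O)c(OC)c(OCc3ccccc3)c(OC)c2OCc2ccccc2)cc1OC | intermediate
10 | (E)-1-[4,6-bis(benzyloxy)-2-hydroxy-3,5-dimethoxyphenyl]-3-(2,4,5-trimethoxyphenyl)prop-2-en-1-one | COc1cc(OC)c(/C=C/C(=O)c2c(O)c(OC)c(OCc3ccccc3)c(OC)c2OCc2ccccc2)cc1OC | intermediate
11 | 5,7-bis(benzyloxy)-6,8-dimethoxy-2-(2,4,5-trimethoxyphenyl)chroman-4-one (racemic) | COc1cc(OC)c(C2CC(=O)c3c(OCc4ccccc4)c(OC)c(OCc4ccccc4)c(OC)c3O2)cc1OC | intermediate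
12 | 5,7-bis(benzyloxy)-6,8-dimethoxy-2-(2,4,5-trimethoxyphenyl)-4H-chromen-4-one | COc1cc(OC)c(-c2cc(=O)c3c(OCc4ccccc4)c(OC)c(OCc4ccccc4)c(OC)c3o2)cc1OC | intermediate
13 | 5,7-bis(benzyloxy)-2,3-epoxy-6,8-dimethoxy-2-(2,4,5-trimethoxyphenyl)chroman-4-one (racemic) | COc1cc(OC)c(C23OC2C(=O)c2c(OCc4ccccc4)c(OC)c(OCc4ccccc4)c(OC)c2O3)cc1OC | intermediate
14 | 5,7-bis(benzyloxy)-3-hydroxy-6,8-dimethoxy-2-(2,4,5-trimethoxyphenyl)-4H-chromen-4-one | COc1cc(OC)c(-c2oc3c(OC)c(OCc4ccccc4)c(OC)c(OCc4ccccc4)c3c(=O)c2O)cc1OC | intermediate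
15 | 5,7-bis(benzyloxy)-3,6,8-trimethoxy-2-(2,4,5-trimethoxyphenyl)-4H-chromen-4-one | COc1cc(OC)c(-c2oc3c(OC)c(OCc4ccccc4)c(OC)c(OCc4ccccc4)c3c(=O)c2OC)cc1OC | intermediate
16 | 5,7-dihydroxy-3,6,8-trimethoxy-2-(2,4,5-trimethoxyphenyl)-4H-chromen-4-one (5,7-dihydroxy-3,6,8,2',4',5'-hexamethoxyflavone) | COc1cc(OC)c(-c2oc3c(OC)c(O)c(OC)c(O)c3c(=O)c2OC)cc1OC | target

## Step count and risks

Total step count: 8. Longest linear sequence: 8 steps (1 to 16); aldehyde 8 is bought and enters in step 4.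

**Step 3 (double copper-catalysed methoxylation).** The risks are hydrodebromination and incomplete exchange at the bromide flanked by two benzyloxy groups. The fallback sets out from 3 and comes back at 16; it moves the oxygenation of ring A to the end, where the two free phenols direct it. Ketone 3 is condensed with 8 (KOH, EtOH) to the chalcone (E)-1-[2,4-bis(benzyloxy)-6-hydroxyphenyl]-3-(2,4,5-trimethoxyphenyl)prop-2-en-1-one F1. I2/DMSO cyclises it to 5,7-bis(benzyloxy)-2-(2,4,5-trimethoxyphenyl)-4H-chromen-4-one F2. DMDO then p-TsOH gives 5,7-bis(benzyloxy)-3-hydroxy-2-(2,4,5-trimethoxyphenyl)-4H-chromen-4-one F3. MeI/K2CO3 gives 5,7-bis(benzyloxy)-3-methoxy-2-(2,4,5-trimethoxyphenyl)-4H-chromen-4-one F4, and H2 over Pd/C gives 5,7-dihydroxy-3-methoxy-2-(2,4,5-trimethoxyphenyl)-4H-chromen-4-one F5. NBS (2.0 equiv, DMF, 0 °C) brominates the phloroglucinol-type ring A at C6 and C8 to 6,8-dibromo-5,7-dihydroxy-3-methoxy-2-(2,4,5-trimethoxyphenyl)-4H-chromen-4-one F6. NaOMe/CuBr in DMF/MeOH then replaces both bromines by methoxy and gives 16.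

**Step 6 (dioxirane oxidation at C3).** The risks are slow epoxidation of the electron-poor C2–C3 bond and competing oxidation of the electron-rich rings or benzylic positions. The fallback sets out from 10 and comes back at 14; it bypasses flavone 12 by an Algar–Flynn–Oyamada reaction. Chalcone 10 is treated with 30% H2O2 and NaOH in MeOH/THF at 0 °C to rt. Epoxidation of the enone and 6-endo closure by the phenoxide give racemic trans-5,7-bis(benzyloxy)-3-hydroxy-6,8-dimethoxy-2-(2,4,5-trimethoxyphenyl)chroman-4-one F7, which is not isolated and is oxidised in the same pot to 14. The known weakness is aurone formation from chalcones with a 6'-alkoxy group, so the reaction is kept cold and the aurone is removed by chromatography.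

**Step 5 (iodine/DMSO cyclisation).** The risks are partial loss of the 5-O-benzyl group to the HI formed and incomplete dehydrogenation. The fallback sets out from 10 and comes back at 12; it separates ring closure from oxidation. Chalcone 10 is isomerised with NaOAc in refluxing EtOH to racemic flavanone 11, which is now isolated. It is then dehydrogenated with DDQ in refluxing 1,4-dioxane to flavone 12, with no iodide or acid present.

## Further compounds

F1 | step 3 | (E)-1-[2,4-bis(benzyloxy)-6-hydroxyphenyl]-3-(2,4,5-trimethoxyphenyl)prop-2-en-1-one | COc1cc(OC)c(/C=C/C(=O)c2c(O)cc(OCc3ccccc3)cc2OCc2ccccc2)cc1OC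
F2 | step 3 | 5,7-bis(benzyloxy)-2-(2,4,5-trimethoxyphenyl)-4H-chromen-4-one | COc1cc(OC)c(-c2cc(=O)c3c(OCc4ccccc4)cc(OCc4ccccc4)cc3o2)cc1OC
F3 | step 3 | 5,7-bis(benzyloxy)-3-hydroxy-2-(2,4,5-trimethoxyphenyl)-4H-chromen-4-one | COc1cc(OC)c(-c2oc3cc(OCc4ccccc4)cc(OCc4ccccc4)c3c(=O)c2O)cc1OC
F4 | step 3 | 5,7-bis(benzyloxy)-3-methoxy-2-(2,4,5-trimethoxyphenyl)-4H-chromen-4-one | COc1cc(OC)c(-c2oc3cc(OCc4ccccc4)cc(OCc4ccccc4)c3c(=O)c2OC)cc1OC
F5 | step 3 | 5,7-dihydroxy-3-methoxy-2-(2,4,5-trimethoxyphenyl)-4H-chromen-4-one | COc1cc(OC)c(-c2oc3cc(O)cc(O)c3c(=O)c2OC)cc1OC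
F6 | step 3 | 6,8-dibromo-5,7-dihydroxy-3-methoxy-2-(2,4,5-trimethoxyphenyl)-4H-chromen-4-one | COc1cc(OC)c(-c2oc3c(Br)c(O)c(Br)c(O)c3c(=O)c2OC)cc1OC
F0 | step 5 | none | none
F7 | step 6 | trans-5,7-bis(benzyloxy)-3-hydroxy-6,8-dimethoxy-2-(2,4,5-trimethoxyphenyl)chroman-4-one (racemate; the 2R,3R enantiomer is drawn) | O[C@@H]1[C@@H](c2cc(OC)c(OC)cc2OC)Oc2c(OC)c(OCc3ccccc3)c(OC)c(OCc3ccccc3)c2C1=O
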